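The ten-membered ring is traced back across C1–C2 to a six-membered ring C4–C9: the C9 ketone with C10, the C1–C2 bond and the C3–C4 unit (later the C4 carbinol) form the 1,5-pattern of an oxy-Cope product. One anionic [3,3] shift enlarges a carvone-derived cyclohexane to the cyclodecenone, forms C1–C2, sets C2 and, on enolate protonation, C10, and leaves an E C3=C4 alkene for hydration. The precursor is a fully substituted cyclohexanol: C9 carries OH and isopropenyl; C4 carries methyl and, trans to that isopropenyl, an E-(4-methoxybenzyloxy)vinyl arm; C5/C6 carry a disiloxane-bridged diol, C7 isopropenyl and C8 an acetal ether.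

Key step: step 14

Remark: locants are those of the target (ring C1–C10, lactone carbons C11–C13); on six-membered intermediates the ring is C9–C4–C5–C6–C7–C8, α is the face carrying the C7 isopropenyl group and β the opposite face.

Step 1
Reactants: 1 (S)-carvone
Product: 3 4α-(hydroxymethyl)-4β-methyl-5β-(phenylselanyl)-7α-isopropenylcyclohexan-9-one, via enol silane 2 (not isolated)
Conditions: PhSeSiMe3, Me3SiOTf (cat.), CH2Cl2, −78 °C; then 1,3,5-trioxane, TiCl4, −78 to −40 °C; aq. NaHCO3
Reagents that add atoms: phenylselenotrimethylsilane, C[Si](C)(C)[Se]c1ccccc1; 1,3,5-trioxane (formaldehyde source), C1OCOCO1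
Why: Tandem silyl-triflate-catalysed conjugate addition of the selenosilane and Mukaiyama aldol reaction with formaldehyde: PhSe should add to C5 anti to the C7 isopropenyl group and the electrophile should enter C4 anti to the pseudoaxial C5 selenide, so the hydroxymethyl arm is α and the methyl β.

Step 2
Reactants: 3 4α-(hydroxymethyl)-4β-methyl-5β-(phenylselanyl)-7α-isopropenylcyclohexan-9-one
Product: 4 4α-(hydroxymethyl)-4β-methyl-5β-(phenylselanyl)-7α-isopropenylcyclohexan-9β-ol
Conditions: Me4NBH(OAc)3, AcOH/MeCN, −30 °C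
Reagents that add atoms: none
Why: Evans–Saksena hydroxyl-directed reduction: the acetoxyborohydride bound to the α-face CH2OH should deliver hydride to the α face of C9 and give the 9β-alcohol (anti 1,3-diol).

Step 3
Reactants: 4 4α-(hydroxymethyl)-4β-methyl-5β-(phenylselanyl)-7α-isopropenylcyclohexan-9β-ol
Product: 6 4α-(hydroxymethyl)-4β-methyl-7α-isopropenylcyclohex-5-en-9β-ol, via selenoxide 5 (not isolated)
Conditions: NaIO4, NaHCO3, MeOH/H2O, 0 °C to rt
Reagents that add atoms: none
Why: Selenoxide syn-elimination can only take a hydrogen from C6 because C4 is quaternary, which should place the ring alkene at C5=C6 without touching the isopropenyl group.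

Step 4
Reactants: 6 4α-(hydroxymethyl)-4β-methyl-7α-isopropenylcyclohex-5-en-9β-ol
Product: 7 9β-hydroxy-4β-methyl-7α-isopropenylcyclohex-5-ene-4α-carbaldehyde
Conditions: TEMPO (cat.), PhI(OAc)2, CH2Cl2, rt
Reagents that add atoms: none
Why: Oxoammonium (TEMPO) oxidation is selective for the primary alcohol over the hindered secondary C9 alcohol and should give the non-enolisable aldehyde.

Step 5
Reactants: 7 9β-hydroxy-4β-methyl-7α-isopropenylcyclohex-5-ene-4α-carbaldehyde
Product: 8 4α-[(E)-2-iodovinyl]-4β-methyl-7α-isopropenylcyclohex-5-en-9β-ol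
Conditions: CrCl2, CHI3, THF, 0 °C to rt
Reagents that add atoms: iodoform, IC(I)I
Why: Takai iodo-olefination of the aldehyde adds the C2 carbon and should give the E alkenyl iodide, as is usual for α-branched aldehydes.

Step 6
Reactants: 8 4α-[(E)-2-iodovinyl]-4β-methyl-7α-isopropenylcyclohex-5-en-9β-ol
Product: 9 5β,6β-epoxy-4α-[(E)-2-iodovinyl]-4β-methyl-7α-isopropenylcyclohexan-9β-ol
Conditions: VO(acac)2 (cat.), tBuOOH, CH2Cl2, 0 °C to rt
Reagents that add atoms: tert-butyl hydroperoxide, CC(C)(C)OO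
Why: Vanadium-catalysed hydroxyl-directed epoxidation of a cyclohex-3-enol: the pseudoaxial 9β-OH should deliver oxygen to the β face of C5=C6 only, while the isopropenyl and iodovinyl alkenes lie out of its reach.

Step 7
Reactants: 9 5β,6β-epoxy-4α-[(E)-2-iodovinyl]-4β-methyl-7α-isopropenylcyclohexan-9β-ol
Product: 10 5β,6β-epoxy-4α-[(E)-2-iodovinyl]-4β-methyl-7α-isopropenylcyclohexan-9-one
Conditions: Dess–Martin periodinane, NaHCO3, CH2Cl2, 0 °C to rt
Reagents that add atoms: none
Why: Dess–Martin oxidation should return the C9 ketone under buffered conditions that leave the epoxide and the alkenyl iodide intact.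

Step 8
Reactants: 10 5β,6β-epoxy-4α-[(E)-2-iodovinyl]-4β-methyl-7α-isopropenylcyclohexan-9-one
Product: 11 5β,6α-dihydroxy-4α-[(E)-2-iodovinyl]-4β-methyl-7α-isopropenylcyclohexan-9-one
Conditions: HClO4 (cat.), THF/H2O, rt
Reagents that add atoms: water, O
Why: Acid-catalysed anti opening of the epoxide (hydrolysis): water should attack C6 with inversion because C5 is neopentylic beside the quaternary C4, giving the 5β,6α-trans-diol.

Step 9
Reactants: 11 5β,6α-dihydroxy-4α-[(E)-2-iodovinyl]-4β-methyl-7α-isopropenylcyclohexan-9-one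
Product: 12 5β,6α-O-(1,1,3,3-tetraisopropyldisiloxane-1,3-diyl) derivative of 11
Conditions: (iPr2SiCl)2O, imidazole, DMF, rt to 40 °C
Reagents that add atoms: 1,3-dichloro-1,1,3,3-tetraisopropyldisiloxane, CC(C)[Si](Cl)(C(C)C)O[Si](Cl)(C(C)C)C(C)C
Why: Silylation with the bifunctional dichlorodisiloxane should bridge the trans-diequatorial vicinal diol in one operation and fix the chair in which the C4 methyl and the C7 isopropenyl group are axial.

Step 10
Reactants: 12 5β,6α-O-(1,1,3,3-tetraisopropyldisiloxane-1,3-diyl) derivative of 11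
Product: 14 8β-hydroxy derivative of 12, via potassium enolate 13 (not isolated)
Conditions: KN(SiMe3)2, THF, −78 °C; 2-(phenylsulfonyl)-3-phenyloxaziridine, −78 °C; AcOH
Reagents that add atoms: 2-(phenylsulfonyl)-3-phenyloxaziridine, O=S(=O)(c1ccccc1)N1OC1c1ccccc1
Why: The ketone can enolise only toward C8, and Davis α-hydroxylation of the potassium enolate should enter anti to the pseudoaxial C7 isopropenyl group to give the 8β-alcohol, whose configuration is corrected in step 11.

Step 11
Reactants: 14 8β-hydroxy derivative of 12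
Product: 16 8α-(2-methoxypropan-2-yloxy) ketone, via 8β-acetal 15 (not isolated)
Conditions: 2-methoxypropene, PPTS (cat.), CH2Cl2, 0 °C; then DBU, PhMe, 60 °C
Reagents that add atoms: 2-methoxypropene, C=C(C)OC
Why: Acid-catalysed acetalisation followed by base-mediated enolisation and reprotonation (thermodynamic epimerisation α to the ketone) should move the C8 ether from the axial position syn to the axial C4 methyl into the equatorial α position.

Step 12
Reactants: 16 8α-(2-methoxypropan-2-yloxy) ketone; 17 4-methoxybenzyl alcohol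
Product: 18 4α-[(E)-2-(4-methoxybenzyloxy)vinyl] ketone
Conditions: CuI (cat.), 3,4,7,8-tetramethyl-1,10-phenanthroline (cat.), Cs2CO3, PhMe, 80 °C
Reagents that add atoms: 4-methoxybenzyl alcohol (17), COc1ccc(CO)cc1
Why: Copper-catalysed Ullmann-type C–O coupling of an alkenyl iodide with a primary alcohol proceeds with retention of alkene geometry and should give the E enol ether.

Step 13
Reactants: 18 4α-[(E)-2-(4-methoxybenzyloxy)vinyl] ketone; 19 isopropenylmagnesium bromide
Product: 20 9α-hydroxy-9β-isopropenyl-4α-[(E)-2-(4-methoxybenzyloxy)vinyl]-4β-methyl-5β,6α-O-(tetraisopropyldisiloxanediyl)-7α-isopropenyl-8α-(2-methoxypropan-2-yloxy)cyclohexane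
Conditions: isopropenylMgBr, THF, −78 to 0 °C; aq. NaHCO3
Reagents that add atoms: isopropenylmagnesium bromide (19), C=C(C)[Mg]Br
Why: Chelation-assisted Grignard 1,2-addition: axial approach is blocked by the syn-axial C7 isopropenyl group, so the nucleophile should enter equatorially on the β face and give the axial 9α-alcohol with the two alkenyl groups trans.

Step 14
Reactants: 20 9α-hydroxy-9β-isopropenyl-4α-[(E)-2-(4-methoxybenzyloxy)vinyl]-4β-methyl-5β,6α-O-(tetraisopropyldisiloxanediyl)-7α-isopropenyl-8α-(2-methoxypropan-2-yloxy)cyclohexane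
Product: 23 (E)-2-(4-methoxybenzyloxy)-4,10-dimethyl-5,6-O-(tetraisopropyldisiloxanediyl)-7-isopropenyl-8-(2-methoxypropan-2-yloxy)cyclodec-3-en-9-one, via potassium alkoxide 21 (not isolated), via potassium enolate 22 (not isolated)
Conditions: KH, 18-crown-6, THF, 0 °C to rt; then AcOH, THF, −78 °C
Reagents that add atoms: none
Why: KH forms the C9 potassium alkoxide, whose charge accelerates a concerted [3,3] sigmatropic shift (anionic oxy-Cope rearrangement) that forms C1–C2, breaks C4–C9 and gives the ring-enlarged enolate, which is protonated at C10 on quench; the closest known class is the ring expansion of trans-1,2-dialkenylcyclohexanols to cyclodec-5-enones. The ten-membered ring is not closed end to end but arises by four-atom ring expansion through a chair transition state, a trans-decalin-like array in which both alkenyl groups are equatorial. C2 is controlled by that chair together with the E enol ether, which places the benzyloxy group pseudo-equatorial, and the same chair makes C3=C4 E. C10 is controlled by kinetic protonation of the enolate on its outer face, the inner face being covered by the ring. The step needs chair over boat selectivity and an alkoxide that stays free, which the trans-diequatorial alkenyl groups on the disiloxane-locked chair and the acetal instead of a silyl ether on the neighbouring C8 oxygen should secure.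

Step 15
Reactants: 23 (E)-2-(4-methoxybenzyloxy)-4,10-dimethyl-5,6-O-(tetraisopropyldisiloxanediyl)-7-isopropenyl-8-(2-methoxypropan-2-yloxy)cyclodec-3-en-9-one
Product: 24 8-hydroxy ketone (8-O-deprotected 23)
Conditions: PPTS (cat.), MeOH, 0 °C to rt
Reagents that add atoms: none
Why: Acid-catalysed transacetalisation to methanol should remove the ketal-type ether under conditions too mild for the disiloxane, the benzylic ether or the centres next to the ketone.

Step 16
Reactants: 24 8-hydroxy ketone (8-O-deprotected 23)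
Product: 25 8-O-isobutyryl ketone
Conditions: (iPrCO)2O, DMAP (cat.), pyridine, CH2Cl2, 0 °C
Reagents that add atoms: isobutyric anhydride, CC(C)C(=O)OC(=O)C(C)C
Why: DMAP-catalysed acylation of the only free hydroxyl should install the C8 isobutyrate while C5 and C6 are still masked.

Step 17
Reactants: 25 8-O-isobutyryl ketone
Product: 26 5,6-diol 8-isobutyrate
Conditions: HF·pyridine, pyridine, THF, 0 °C to rt
Reagents that add atoms: none
Why: Fluoride-mediated Si–O cleavage (desilylation) should free both diol oxygens and leave the ester, the benzylic ether and the alkenes untouched.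

Step 18
Reactants: 26 5,6-diol 8-isobutyrate
Product: 27 3,4-epoxy 5,6-diol (oxygen on the outer face of the former alkene)
Conditions: VO(acac)2 (cat.), tBuOOH, CH2Cl2, 0 °C
Reagents that add atoms: tert-butyl hydroperoxide, CC(C)(C)OO
Why: Vanadium-catalysed epoxidation directed by the allylic C5 hydroxyl, which lies on the outer face of the E alkene (anti to the bond broken in step 14), should set the C4–O bond of the target and outrun the isopropenyl group, which is only homoallylic to the C6 hydroxyl.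

Step 19
Reactants: 27 3,4-epoxy 5,6-diol (oxygen on the outer face of the former alkene)
Product: 28 3-(phenylselanyl)-4,5,6-triol
Conditions: PhSeH, Ti(OiPr)4, CH2Cl2, rt
Reagents that add atoms: benzeneselenol, [SeH]c1ccccc1
Why: Titanium-mediated opening of a 2,3-epoxy alcohol by a chalcogen nucleophile is selective for the carbon remote from the carbinol, so SN2 attack with inversion at secondary C3 should leave the tertiary C4–O bond intact without reducing the ketone or the ester.

Step 20
Reactants: 28 3-(phenylselanyl)-4,5,6-triol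
Product: 29 4,5,6-triol (C3 methylene)
Conditions: Bu3SnH, AIBN (cat.), PhMe, 80 °C
Reagents that add atoms: none
Why: Radical-chain reduction with the tin hydride cleaves the C–Se bond and should give the C3 methylene with no effect on C4.

Step 21
Reactants: 29 4,5,6-triol (C3 methylene)
Product: 30 12-hydroxy-4,5,6-triol
Conditions: SeO2 (cat.), tBuOOH, CH2Cl2, rt
Reagents that add atoms: tert-butyl hydroperoxide, CC(C)(C)OO
Why: Selenium dioxide allylic oxidation (ene reaction then [2,3] shift) of the only remaining alkene should hydroxylate the methyl group of the 1,1-disubstituted isopropenyl unit in preference to the hindered C7 methine.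

Step 22
Reactants: 30 12-hydroxy-4,5,6-triol
Product: 33 6,12-lactone (2-O-(4-methoxybenzyl)-5-O-deangeloyl target), via enal 31 (not isolated), via lactol 32 (not isolated)
Conditions: MnO2 (excess), CH2Cl2, rt
Reagents that add atoms: none
Why: Oxidative lactonisation: MnO2 oxidises only the allylic alcohol, the enal is captured by the C6 hydroxyl as the five-membered lactol in preference to a six-membered one on C5, and further oxidation should give the α-methylene lactone, whose cis fusion follows from the existing C6 and C7 centres.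

Step 23
Reactants: 33 6,12-lactone (2-O-(4-methoxybenzyl)-5-O-deangeloyl target); 34 angelic acid
Product: 36 2-O-(4-methoxybenzyl) ether of the target, via mixed anhydride 35 (not isolated)
Conditions: 34, 2,4,6-trichlorobenzoyl chloride, Et3N, PhMe, rt; then 33, 80 °C
Reagents that add atoms: angelic acid (34), C/C=C(/C)C(=O)O
Why: Yamaguchi esterification through the mixed anhydride, run without a nucleophilic catalyst, should acylate the secondary C5 hydroxyl (the tertiary C4 hydroxyl is inert) and keep the Z geometry of the angelate.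

Step 24
Reactants: 36 2-O-(4-methoxybenzyl) ether of the target
Product: 37 CNP0184688.2 (target)
Conditions: DDQ, CH2Cl2/pH 7 buffer, 0 °C
Reagents that add atoms: none
Why: Oxidative cleavage of the 4-methoxybenzyl ether by DDQ should free the C2 hydroxyl without affecting the α-methylene lactone, the two esters or the ketone.

Compound list
1 | (S)-carvone | CC1=CC[C@@H](CC1=O)C(C)=C | starting material
2 | C9=C4 trimethylsilyl enol ether of 5β-(phenylselanyl)dihydrocarvone | C[Si](C)(C)OC1=C(C)[C@@H]([Se]c2ccccc2)C[C@H](C(C)=C)C1 | intermediate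
3 | 4α-(hydroxymethyl)-4β-methyl-5β-(phenylselanyl)-7α-isopropenylcyclohexan-9-one | O=C1[C@](C)(CO)[C@@H]([Se]c2ccccc2)C[C@H](C(C)=C)C1 | intermediate
4 | 4α-(hydroxymethyl)-4β-methyl-5β-(phenylselanyl)-7α-isopropenylcyclohexan-9β-ol | O[C@H]1[C@](C)(CO)[C@@H]([Se]c2ccccc2)C[C@H](C(C)=C)C1 | intermediate
5 | selenoxide of 4 (selenium configuration undefined) | O[C@H]1[C@](C)(CO)[C@@H]([Se](=O)c2ccccc2)C[C@H](C(C)=C)C1 | intermediate
6 | 4α-(hydroxymethyl)-4β-methyl-7α-isopropenylcyclohex-5-en-9β-ol | O[C@H]1[C@](C)(CO)C=C[C@H](C(C)=C)C1 | intermediate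
7 | 9β-hydroxy-4β-methyl-7α-isopropenylcyclohex-5-ene-4α-carbaldehyde | O[C@H]1[C@](C)(C=O)C=C[C@H](C(C)=C)C1 | intermediate
8 | 4α-[(E)-2-iodovinyl]-4β-methyl-7α-isopropenylcyclohex-5-en-9β-ol | O[C@H]1[C@](C)(/C=C/I)C=C[C@H](C(C)=C)C1 | intermediate
9 | 5β,6β-epoxy-4α-[(E)-2-iodovinyl]-4β-methyl-7α-isopropenylcyclohexan-9β-ol | O[C@H]1[C@](C)(/C=C/I)[C@H]2O[C@H]2[C@H](C(C)=C)C1 | intermediate
10 | 5β,6β-epoxy-4α-[(E)-2-iodovinyl]-4β-methyl-7α-isopropenylcyclohexan-9-one | O=C1[C@](C)(/C=C/I)[C@H]2O[C@H]2[C@H](C(C)=C)C1 | intermediate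
11 | 5β,6α-dihydroxy-4α-[(E)-2-iodovinyl]-4β-methyl-7α-isopropenylcyclohexan-9-one | O=C1[C@](C)(/C=C/I)[C@@H](O)[C@H](O)[C@H](C(C)=C)C1 | intermediate
12 | 5β,6α-O-(1,1,3,3-tetraisopropyldisiloxane-1,3-diyl) derivative of 11 | O=C1[C@](C)(/C=C/I)[C@H]2O[Si](C(C)C)(C(C)C)O[Si](C(C)C)(C(C)C)O[C@@H]2[C@H](C(C)=C)C1 | intermediate
13 | potassium C8=C9 enolate of 12 | [K+].[O-]C=1[C@](C)(/C=C/I)[C@H]2O[Si](C(C)C)(C(C)C)O[Si](C(C)C)(C(C)C)O[C@@H]2[C@H](C(C)=C)C=1 | intermediate
14 | 8β-hydroxy derivative of 12 | O=C1[C@](C)(/C=C/I)[C@H]2O[Si](C(C)C)(C(C)C)O[Si](C(C)C)(C(C)C)O[C@@H]2[C@H](C(C)=C)[C@H]1O | intermediate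
15 | 8β-(2-methoxypropan-2-yl) ether of 14 | O=C1[C@](C)(/C=C/I)[C@H]2O[Si](C(C)C)(C(C)C)O[Si](C(C)C)(C(C)C)O[C@@H]2[C@H](C(C)=C)[C@H]1OC(C)(C)OC | intermediate
16 | 8α-(2-methoxypropan-2-yloxy) ketone (C8 epimer of 15) | O=C1[C@](C)(/C=C/I)[C@H]2O[Si](C(C)C)(C(C)C)O[Si](C(C)C)(C(C)C)O[C@@H]2[C@H](C(C)=C)[C@@H]1OC(C)(C)OC | intermediate
17 | 4-methoxybenzyl alcohol | COc1ccc(CO)cc1 | starting material
18 | 4α-[(E)-2-(4-methoxybenzyloxy)vinyl] ketone | O=C1[C@](C)(/C=C/OCc3ccc(OC)cc3)[C@H]2O[Si](C(C)C)(C(C)C)O[Si](C(C)C)(C(C)C)O[C@@H]2[C@H](C(C)=C)[C@@H]1OC(C)(C)OC | intermediate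
19 | isopropenylmagnesium bromide | C=C(C)[Mg]Br | starting material
20 | oxy-Cope precursor, the 9α-hydroxy-9β-isopropenyl cyclohexane | C=C(C)[C@@]1(O)[C@](C)(/C=C/OCc2ccc(OC)cc2)[C@H]3O[Si](C(C)C)(C(C)C)O[Si](C(C)C)(C(C)C)O[C@@H]3[C@H](C(C)=C)[C@@H]1OC(C)(C)OC | intermediate
21 | potassium alkoxide of 20 | [K+].C=C(C)[C@@]1([O-])[C@](C)(/C=C/OCc2ccc(OC)cc2)[C@H]3O[Si](C(C)C)(C(C)C)O[Si](C(C)C)(C(C)C)O[C@@H]3[C@H](C(C)=C)[C@@H]1OC(C)(C)OC | intermediate
22 | potassium C9=C10 enolate of 23 | [K+].C=C(C)[C@@H]1[C@H](OC(C)(C)OC)/C([O-])=C(C)/C[C@H](OCc2ccc(OC)cc2)/C=C(C)/[C@H]3O[Si](C(C)C)(C(C)C)O[Si](C(C)C)(C(C)C)O[C@H]13 | intermediate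
23 | (E)-2-(4-methoxybenzyloxy)-4,10-dimethyl-5,6-O-(tetraisopropyldisiloxanediyl)-7-isopropenyl-8-(2-methoxypropan-2-yloxy)cyclodec-3-en-9-one | C=C(C)[C@@H]1[C@H](OC(C)(C)OC)C(=O)[C@@H](C)C[C@H](OCc2ccc(OC)cc2)/C=C(C)/[C@H]3O[Si](C(C)C)(C(C)C)O[Si](C(C)C)(C(C)C)O[C@H]13 | intermediate
24 | 8-hydroxy ketone (8-O-deprotected 23) | C=C(C)[C@@H]1[C@H](O)C(=O)[C@@H](C)C[C@H](OCc2ccc(OC)cc2)/C=C(C)/[C@H]3O[Si](C(C)C)(C(C)C)O[Si](C(C)C)(C(C)C)O[C@H]13 | intermediate
25 | 8-O-isobutyryl ketone | C=C(C)[C@@H]1[C@H](OC(=O)C(C)C)C(=O)[C@@H](C)C[C@H](OCc2ccc(OC)cc2)/C=C(C)/[C@H]3O[Si](C(C)C)(C(C)C)O[Si](C(C)C)(C(C)C)O[C@H]13 | intermediate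
26 | 5,6-diol 8-isobutyrate | C=C(C)[C@@H]1[C@H](OC(=O)C(C)C)C(=O)[C@@H](C)C[C@H](OCc2ccc(OC)cc2)/C=C(C)/[C@@H](O)[C@@H]1O | intermediate
27 | 3,4-epoxy 5,6-diol | C=C(C)[C@@H]1[C@H](OC(=O)C(C)C)C(=O)[C@@H](C)C[C@H](OCc2ccc(OC)cc2)[C@H]3O[C@]3(C)[C@@H](O)[C@@H]1O | intermediate
28 | 3-(phenylselanyl)-4,5,6-triol | C=C(C)[C@@H]1[C@H](OC(=O)C(C)C)C(=O)[C@@H](C)C[C@H](OCc2ccc(OC)cc2)[C@H]([Se]c3ccccc3)[C@](C)(O)[C@@H](O)[C@@H]1O | intermediate
29 | 4,5,6-triol (C3 methylene) | C=C(C)[C@@H]1[C@H](OC(=O)C(C)C)C(=O)[C@@H](C)C[C@H](OCc2ccc(OC)cc2)C[C@](C)(O)[C@@H](O)[C@@H]1O | intermediate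
30 | 12-hydroxy-4,5,6-triol | C=C(CO)[C@@H]1[C@H](OC(=O)C(C)C)C(=O)[C@@H](C)C[C@H](OCc2ccc(OC)cc2)C[C@](C)(O)[C@@H](O)[C@@H]1O | intermediate
31 | C12 aldehyde (2-substituted acrolein) | O=CC(=C)[C@@H]1[C@H](OC(=O)C(C)C)C(=O)[C@@H](C)C[C@H](OCc2ccc(OC)cc2)C[C@](C)(O)[C@@H](O)[C@@H]1O | intermediate
32 | 6,12-lactol (mixture at C12) | C=C1C(O)O[C@@H]2[C@H]1[C@H](OC(=O)C(C)C)C(=O)[C@@H](C)C[C@H](OCc3ccc(OC)cc3)C[C@](C)(O)[C@H]2O | intermediate
33 | 6,12-lactone (2-O-(4-methoxybenzyl)-5-O-deangeloyl target) | C=C1C(=O)O[C@@H]2[C@H]1[C@H](OC(=O)C(C)C)C(=O)[C@@H](C)C[C@H](OCc3ccc(OC)cc3)C[C@](C)(O)[C@H]2O | intermediate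
34 | angelic acid | C/C=C(/C)C(=O)O | starting material
35 | angelic 2,4,6-trichlorobenzoic anhydride | C/C=C(/C)C(=O)OC(=O)c1c(Cl)cc(Cl)cc1Cl | intermediate
36 | 2-O-(4-methoxybenzyl) ether of the target | C=C1C(=O)O[C@@H]2[C@H]1[C@H](OC(=O)C(C)C)C(=O)[C@@H](C)C[C@H](OCc3ccc(OC)cc3)C[C@](C)(O)[C@H]2OC(=O)/C(C)=C\C | intermediate
37 | CNP0184688.2 | C=C1C(=O)O[C@@H]2[C@H]1[C@H](OC(=O)C(C)C)C(=O)[C@@H](C)C[C@H](O)C[C@](C)(O)[C@H]2OC(=O)/C(C)=C\C | target

Total step count: 24. Longest linear sequence: 24 steps, from (S)-carvone (1) to 37.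

Steps most likely to fail

Step 14. Proton transfer within the enolate before or during the quench (C9=C10 enolate to C8=C9 enolate), or protonation on the ring-covered face, would erode C10 and C8. The fallback separates rearrangement from protonation. It sets out from 20: the rearrangement is run as before, but enolate 22 is trapped at −78 °C with Me3SiCl/Et3N and isolated as the trimethylsilyl enol ether F1. This is then protodesilylated in a separate operation with Bu4NF/AcOH in THF at −78 °C, so that the proton is delivered under reagent control to the open face. The fallback returns to the route at 23.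

Step 19. The selenol has to reach C3 along a trajectory that points toward the ring interior. Approach may be too slow, or the Lewis acid may instead induce transannular capture of the activated epoxide by the C9 carbonyl oxygen. The fallback sets out from 27 and uses a halohydrin route: iodide is delivered inside the titanium chelate (Ti(OiPr)4, I2, CH2Cl2, 0 °C) to C3, giving the iodohydrin F2. The C–I bond is then reduced with Bu3SnH/AIBN in PhMe at 80 °C. The fallback returns to the route at 29.

Step 23. Acylation of the neopentylic C5 hydroxyl next to the tertiary carbinol may be slow, and the activated angelate may isomerise from Z to E before it is transferred. The fallback builds the alkene after the ester bond. It sets out from 33, which is esterified with 2-[bis(2,2,2-trifluoroethoxy)phosphoryl]propanoic acid (DCC, DMAP, CH2Cl2) to the phosphonate ester F3. A Still–Gennari olefination with acetaldehyde (KN(SiMe3)2, 18-crown-6, THF, −78 °C) then forms the Z-2-methylbut-2-enoate in place. The fallback returns to the route at 36.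

Further compounds
F1 | step 14 | trimethylsilyl enol ether (C9=C10) of 23 | C=C(C)[C@@H]1[C@H](OC(C)(C)OC)/C(O[Si](C)(C)C)=C(C)/C[C@H](OCc2ccc(OC)cc2)/C=C(C)/[C@H]3O[Si](C(C)C)(C(C)C)O[Si](C(C)C)(C(C)C)O[C@H]13
F2 | step 19 | 3-iodo-4,5,6-triol | C=C(C)[C@@H]1[C@H](OC(=O)C(C)C)C(=O)[C@@H](C)C[C@H](OCc2ccc(OC)cc2)[C@H](I)[C@](C)(O)[C@@H](O)[C@@H]1O
F3 | step 23 | 5-O-{2-[bis(2,2,2-trifluoroethoxy)phosphoryl]propanoyl} derivative of 33 (mixture at the phosphonate carbon) | C=C1C(=O)O[C@@H]2[C@H]1[C@H](OC(=O)C(C)C)C(=O)[C@@H](C)C[C@H](OCc3ccc(OC)cc3)C[C@](C)(O)[C@H]2OC(=O)C(C)P(=O)(OCC(F)(F)F)OCC(F)(F)F
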